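The data are calculated with constants of no real substance; the scatter is artificial.

I was asked what share of target in target plus side product the flask would show at an early moment and at the end, so I looked for something that stays put while the amounts move.

- teal: starting material 7.5 mM; coupling partner 7.5 mM; protic impurity 0.25 mM; run made earlier
- flask: starting material 5.0 mM; coupling partner 7.50 mM; protic impurity 0.250 mM; time 8.0 min

- teal (time / s: target / %, side product / %): 10.0: 26.5, 38.5; 15.0: 32.8, 47.4; 25.0: 40.4, 55.1; 40.0: 39.0, 55.0; 50.0: 40.1, 54.8

(each reading ± 1 percentage point)

- what was read earlier has a scatter of 1 percentage point, one standard deviation
- candidate steps: starting material + coupling partner <-> intermediate A; starting material -> decomposition product; intermediate B -> side product; intermediate B -> target; 2 coupling partner -> self-condensation product; starting material + protic impurity -> quenched substrate; starting material <-> intermediate B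

- share of target in target plus side product at 1.2 s
- share of target in target plus side product at 8.0 min

Among the candidate steps, target and side product each arise from intermediate B by a first-order step, so dividing one rate by the other cancels intermediate B. Integrating from the empty start then leaves target over side product equal to the ratio of the two rate constants, a selectivity factor, at any time on that scheme. But the constant had to be read, so I turned to the teal run, where target climbs from 26.5 % at 10.0 s to 40.4 % at 25.0 s. Summing its target readings over its side-product readings gave me a reading of the branching ratio, 0.713, subject to the scatter of those readings, and from it I estimated a share of 41.6 % at both asked times in the flask. The forecast, from its weighted mean, gave 41.7 % (40 % to 43.2 %) and 41.7 % (40.5 % to 43 %), holding that the ratio “shouldn't depend on time, concentration or coupling partner”.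

The flask gave 42.1 % at 1.2 s and 42.1 % at 8.0 min, and the constant of intermediate B to target over that to side product stands at 0.728.

    starting material + coupling partner ⇌ intermediate A (K = 310 L mol⁻¹, k = 219 L mol⁻¹ s⁻¹)
    starting material → decomposition product (k = 3.00 × 10⁻⁴ s⁻¹)
    intermediate B → side product (k = 0.357 s⁻¹)
    intermediate B → target (k = 0.260 s⁻¹)
    2 coupling partner → self-condensation product (k = 36.4 L mol⁻¹ s⁻¹)
    starting material + protic impurity → quenched substrate (k = 405 L mol⁻¹ s⁻¹)
    starting material ⇌ intermediate B (K = 28.0, k = 0.284 s⁻¹)

In the neighbour flask, charged with 0.10 mM of protic impurity, side product ended at 56.6 %, which my ratio turns into 40.4 % of target, and that flask held 41.3 %.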